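The earlier runs and the new flask were generated by integration for substances that don't exist, noise included.

Two questions stood on this flask, and both concern where the starting complex charged has gone at the end.

- the species that holds most of what was charged as starting complex, at 1.5 h (complex with two exchanged / complex with one exchanged / starting complex / complex with three exchanged / over-reaction product)
- the largest share itself, whichever of these holds it, in percent of the starting complex charged

| setting | south-west | west | north | flask |
|---|---|---|---|---|
| starting complex | 1.5 M | 1.5 M | 1.5 M | 1.5 M |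
| incoming ligand | 1.1 M | 1.7 M | 2.25 M | 2.25 M |
| leaving ligand | 0.75 M (fed, over 30 min) | 0.75 M (fed, over 30 min) | 0.38 M (fed, over 30 min) | 0.750 M (fed, over 30 min) |
| protic impurity | 0.15 M | 0.15 M | 0.15 M | 0.150 M |
| remark | run made earlier; the fed solution adds 0.10 times the starting volume | run made earlier; the fed solution adds 0.10 times the starting volume | run made earlier; the fed solution adds 0.10 times the starting volume | the fed solution adds 0.10 times the starting volume |
| time |  |  |  | 1.5 h |

| run | time / min | complex with two exchanged / % | starting complex / % | complex with one exchanged / % | complex with three exchanged / % | over-reaction product / % |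
|---|---|---|---|---|---|---|
| south-west | 8.00 | 1.0 | 39.7 | 2.6 | 0 | 38.7 |
| south-west | 12.0 | 0.4 | 34.4 | 1.5 | 0.6 | 44.7 |
| south-west | 20.0 | 1.4 | 29.2 | 1.1 | 0.9 | 49.9 |
| south-west | 30.0 | 3.2 | 27.4 | 0.3 | 0 | 56.6 |
| south-west | 50.0 | 1.0 | 26.8 | 0 | 0 | 57.2 |
| south-west | 90.0 | 1.2 | 24.9 | 0.2 | 0.2 | 60.9 |
| west | 15.0 | 1.9 | 17.2 | 0.8 | 2.9 | 65.7 |
| west | 30.0 | 1.5 | 11.4 | 0.1 | 1.0 | 75.7 |
| west | 50.0 | 1.4 | 8.7 | 0.1 | 0.5 | 82.8 |
| west | 60.0 | 2.0 | 6.9 | 2.1 | 0.3 | 84.2 |
| west | 80.0 | 1.5 | 6.1 | 0.1 | 0.8 | 87.4 |
| west | 90.0 | 0.6 | 5.1 | 0.3 | 0.1 | 89.7 |
| north | 8.00 | 2.3 | 17.7 | 4.1 | 0 | 59.0 |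
| north | 25.0 | 3.9 | 5.2 | 0.3 | 2.0 | 81.4 |
| north | 40.0 | 4.5 | 3.2 | 0.7 | 1.1 | 87.7 |
| north | 60.0 | 4.7 | 1.5 | 0.2 | 0 | 93.5 |
| north | 90.0 | 3.3 | 0.4 | 0 | 0 | 95.1 |

(readings scatter by 1 percentage point)

- charges are per starting volume, the dose included; the dosed solution carries all of it
- a reading or a percentage of starting complex is of its free form alone

I folded the charges of the flask into one number:

S = (incoming ligand − protic impurity) / starting complex = 1.40

This is the supply ratio, the incoming ligand left once the impurity has taken its equal amount, as a fraction of the starting complex charged. Taking one incoming ligand per product, incoming ligand is the limiting reagent below one, and S is then the ceiling on the product fraction. The south-west run has S = 0.633 and read 60.9% of over-reaction product at 90.0 min.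

One number was not enough, though. South-west should keep 36.7% unturned, yet it read 24.9% of starting complex, and its readings fall 12.6% short of the charge, together 37.5%, so S speaks to the amount unturned but not to its form. Nor does a ceiling say when it is reached: the west run, at S = 1.03, still read 5.1% of starting complex at 90.0 min.

The flask shares its S with the north run, so its ceiling is the whole charge, but it carries twice north's leaving ligand; even so, I took north's reading of 95.1% of over-reaction product at 90.0 min as my figure. The forecast, lower, said over-reaction product at 93%, with “the product slightly below north's” reading.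

The flask gives over-reaction product at 94.8%.

    starting complex + incoming ligand ⇌ leaving ligand + complex with one exchanged (K = 5.00, k = 0.00246 /M/s)
    complex with one exchanged + incoming ligand ⇌ leaving ligand + complex with two exchanged (K = 25.0, k = 6.99 × 10⁻⁴ /M/s)
    complex with two exchanged + incoming ligand ⇌ leaving ligand + complex with three exchanged (K = 0.600, k = 0.00804 /M/s)
    complex with one exchanged → over-reaction product (k = 0.0145 /s)
    protic impurity + incoming ligand → quenched reagent (k = 0.0415 /M/s)
    starting complex ⇌ dormant form (K = 0.574, k = 0.00115 /s)

The excess of S over one, 0.400 of the starting complex charged, is 26.7% of the incoming ligand's own charge. The flask holds 24.2% of that charge at 1.50 h and 26.4% at 15.0 h. A neighbour flask, charged with 0.90 M of incoming ligand and otherwise like this flask, has: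

S = 0.500

Its ceiling on the product is therefore 50.0% of the charge, and the same share should stay unturned. That neighbour ends with 48.6% of over-reaction product, 0.17% of its incoming ligand, 32.2% of starting complex and 18.5% of dormant form.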